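Ym, the catalyst, is charged in the flask at one Ym per 500 Vy, so each Ym must go round many times. Its balance is my starting point: I take the forms of Ym to add up to the charge, with their shares set by how much Vy stands around them. The rate of making Ej is then the charge of Ym times a turnover rate.

| setting | delta | eta | beta | flask |
|---|---|---|---|---|
| Vy | 0.061 M | 0.061 M | 0.061 M | 0.061 M |
| Gu | 4.3 mM | 6.7 mM | 3.05 mM | 3.05 mM |
| Ym | 0.2 mol% | 0.2 mol% | 0.4 mol% | 0.2 mol% |
| remark | run made earlier | run made earlier | run made earlier |  |

| run | time / min | Ej / % |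
|---|---|---|
| delta | 6.00 | 76 |
| delta | 12.0 | 90 |
| delta | 20.0 | 89 |
| delta | 25.0 | 90 |
| delta | 30.0 | 93 |
| eta | 6.00 | 74 |
| eta | 12.0 | 86 |
| eta | 20.0 | 84 |
| eta | 25.0 | 88 |
| eta | 30.0 | 89 |
| beta | 2.50 | 74 |
| beta | 5.00 | 91 |
| beta | 8.00 | 95 |
| beta | 15.0 | 98 |
| beta | 30.0 | 92 |

(each reading ± 2 percentage points)

- the numbers in the tables scatter with a standard deviation of 2 percentage points

- factor on the rate of making Ej when 10 % of the Vy are converted if Ym is charged twice over
- factor on the rate when 10 % of the Vy are converted if Ym is charged at 0.02 mol% instead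

Slowed down, the runs read like this. At the moment asked about, 90.0 % of the Vy is still there, so I expect the turnover rate to lie near its starting value. The middle shows in beta: 74 % is Ej after 2.50 min on 0.4 mol% of Ym, which gives 74.0 min⁻¹, the turnover rate, meaning Ej made per Ym charged per minute, averaged over that time. Delta, with half the Ym, reads 76 % after 6.00 min, or 63.3 min⁻¹ over its longer window. At the end the readings level off: eta reads 89 % after 30.0 min, and taking its Gu charge off its Vy leaves 89.0 %.

My own reckoning holds the turnover rate at this average whatever the Ym and puts the flask at 0.148 min⁻¹ of the charge, an average over beta's window, in which Vy thins out. Twice the Ym gives 0.296 min⁻¹, and 0.02 mol% gives 0.0148 min⁻¹. The forecast says 2 and 0.1: “So doubling Ym doubles the rate: first order in Ym.” My factors are the same.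

The simulation gives 2.00 and 0.100.

    Vy.Ym → Rx (k = 10.0 s⁻¹)
    Vy + Ym ⇌ Vy.Ym (K = 23.0 M⁻¹, k = 120 M⁻¹ s⁻¹)
    Vy + Vy.Ym ⇌ Vy.Vy.Ym, settled at all times (K = 34.0 M⁻¹)
    Rx ⇌ Ym + Ej (K = 0.150 M, k = 6.20 s⁻¹)
    Vy + Gu → Vy.Gu (k = 1.20 M⁻¹ s⁻¹)

After 0.344 min the flask makes Ej at 0.175 min⁻¹ of the charge, a turnover rate of 87.7 min⁻¹ for that moment, where the 74.0 min⁻¹ read from beta is an average over 2.50 min. At 0.02 mol% the rate is 0.0176 min⁻¹ of the charge, the same turnover rate on a tenth of the Ym. In the flask part of the Ym sits as Vy.Vy.Ym, which holds the turnover rate down: without that association, the flask's rate at 10 % conversion stands at 1.37 times the actual one.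

The runs are simulated from invented constants.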